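Watch the side product.

| setting | Monday's | Thursday's | blue | amber | red |
|---|---|---|---|---|---|
| starting material | 0.50 M | 0.50 M | 0.50 M | 0.50 M | 0.50 M (fed, over 80 s) |
| reagent | 0.50 M | 0.25 M | 0.500 M | 0.500 M (fed, over 80 s) | 0.500 M |
| remark | run made earlier | run made earlier | everything together at the start | all else is in the flask from the start; the feed brings no volume worth counting | all else is in the flask from the start; the feed brings no volume worth counting |
| time |  |  | 3.0 min | 3.0 min | 3.0 min |

- Monday's (time / s: bis adduct / %, side product / %): 10.0: 8.5, 0.5; 15.0: 14.8, 1.9; 30.0: 12.9, 2.4; 60.0: 13.0, 8.8; 120: 9.7, 22.1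
- Thursday's (time / s: bis adduct / %, side product / %): 10.0: 3.0, 0; 20.0: 6.5, 2.2

(standard deviation of a reading: 1 percentage point)



1. the flask with the highest share of bis adduct in bis adduct plus side product ("all alike" if they lie within 1.5 percentage points) (blue / amber / red / all alike)
2. share of bis adduct in bis adduct plus side product at the end, blue
3. share of bis adduct in bis adduct plus side product at the end, amber
4. share of bis adduct in bis adduct plus side product at the end, red

I read the runs as a ladder of times. On the lowest rung, bis adduct in Monday's run had reached 14.8% by 15.0 s and stood at 12.9% at 30.0 s. Next comes side product, and I replaced its curve by its mean slope. The side-product clock c is the fraction of the charge gained per minute between Monday's last two readings, 0.133 min⁻¹. The earlier pair of readings gives 0.128 min⁻¹, so the straight line costs little. Run backwards, the line reaches zero after a lag L of 20.3 s.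

The next rung is the feed. A steady feed delivers on average at half its 80 s, a delay of 40.0 s, longer than L, and I added it to the lag in amber and red. At 3.0 min I reckoned side product at 35.4% in blue and 26.5% in amber and red. Keeping Monday's last 9.7% of bis adduct, the share, or selectivity, came to 21.5% in blue and 26.8% in the delayed pair, which I could not separate.

The forecast named red, with 19% for blue, 27% for amber and 57% for red. For red it expected bis adduct “decaying to about 24, with side about 18”.

The flasks gave 18.6% in blue, 34.3% in amber and 28.0% in red, so amber stood highest.

    starting material + reagent → first product + by-product (k = 0.0663 L mol⁻¹ s⁻¹)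
    reagent + first product ⇌ bis adduct + by-product (K = 0.890, k = 0.372 L mol⁻¹ s⁻¹)
    first product → side product (k = 0.0117 s⁻¹)
    starting material ⇌ dormant form (K = 2.57, k = 0.0602 s⁻¹)

In amber at 1.36 min, first product went to side product at 0.098 of the forward rate of its step to bis adduct. In amber at 3.00 min, that reversible step relaxed in 2.72 s, far shorter than the 3.0 min of the run. Side product stood at 34.2% in blue against my 35.4%, and at 25.3% in red and 20.7% in amber against my 26.5%. Carried on from amber's end by c, amber read at 5.0 min should hold 47.3%, and it held 43.7%.

All runs are simulated for an exercise.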